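**Retrosynthetic overview**

- Agrimol B is a central (S)-2-methylbutanoylphloroglucinol ring joined through two CH2 bridges to two identical outer rings. Both aryl–CH2 bonds to the central ring are cut last (twofold Friedel–Crafts benzylation by a hydroxymethylated outer unit through its ortho-quinone methide).
- The strategy rests on the outer benzene ring. Its six carbons carry in turn butanoyl, OH, CH2, OH, CH3 and OCH3, so carbon and oxygen substituents alternate and the CH3-, CH3O- and butanoyl-bearing carbons are contiguous.
- This pattern maps onto four carbons of a trioxygenated pentadiene, C(OBn)(OSiMe3)=CH–C(OSiMe3)=CH–CH3, plus the two alkyne carbons of CH3O–C≡C–C(O)C3H7. The ring bonds C(CH3)–C(OCH3) and C(OBn)–C(butanoyl) are disconnected.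
- Ring order: the outer ring is the only ring built (once, used twice). The central ring is phloroglucinol acylated with the (S)-acid chloride. The bridge carbons come from a formyl group placed on the last free CH of the outer ring.

Key step: step 6

Assumption: the double-bond geometry of 4 and 5 does not matter, because it is erased on aromatisation. If cycloadduct 13 expels benzyl alcohol instead of trimethylsilanol, the product is 16 itself, which is combined with the material from step 7.

**Step 1**
Reactants: 1 methyl 3-oxopentanoate; 2 benzyl alcohol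
Product: 3 benzyl 3-oxopentanoate
Conditions: BnOH (1.1 equiv), DMAP (0.1 equiv), toluene, reflux, MeOH distilled off
Reagents that add atoms: none
Why: DMAP-catalysed transesterification of a β-keto ester, driven by removal of methanol.

**Step 2**
Reactants: 3 benzyl 3-oxopentanoate
Product: 4 benzyl 3-(trimethylsilyloxy)pent-2-enoate (E/Z mixture)
Conditions: Me3SiCl, Et3N, hexane, 25 °C; filtration, distillation
Reagents that add atoms: chlorotrimethylsilane, C[Si](C)(C)Cl
Why: O-silylation of the enolised β-keto ester with silyl chloride and amine base is the standard first stage of bis(silyl enol ether) synthesis.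

**Step 3**
Reactants: 4 benzyl 3-(trimethylsilyloxy)pent-2-enoate
Product: 5 (1Z,3Z)-1-(benzyloxy)-1,3-bis(trimethylsilyloxy)penta-1,3-diene (drawn as one isomer; any geometry serves)
Conditions: LiN(iPr)2 (commercial solution, 1.1 equiv), THF, −78 °C; Me3SiCl, −78 → 0 °C; hexane, filtration under argon; used crude
Reagents that add atoms: chlorotrimethylsilane, C[Si](C)(C)Cl
Why: Kinetic γ-deprotonation of the silyl enol ether and O-silylation of the dienolate (Chan-type diene synthesis) gives the 1-alkoxy-1,3-bis(silyloxy)diene.

**Step 4**
Reactants: 6 butanoyl chloride; 7 N,O-dimethylhydroxylamine hydrochloride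
Product: 8 N-methoxy-N-methylbutanamide
Conditions: Et3N (2.2 equiv), CH2Cl2, 0 → 25 °C
Reagents that add atoms: none
Why: Schotten–Baumann-type N-acylation gives the Weinreb amide.

**Step 5**
Reactants: 9 chloroacetaldehyde dimethyl acetal; 8 N-methoxy-N-methylbutanamide
Product: 12 1-methoxyhex-1-yn-3-one, via lithium methoxyacetylide 10 (not isolated), via lithium hemiaminal adduct 11 (not isolated)
Conditions: Et2NH, n-BuLi (3.0 equiv per 9), THF, 0 °C; 9 (1.3 equiv), 0 °C; 8 (1.0 equiv), −78 → −20 °C; inverse quench into cold aqueous NaH2PO4; rapid filtration through Et3N-deactivated silica; used at once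
Reagents that add atoms: none
Why: Threefold base-induced elimination of the chloroacetal gives the lithium alkoxyacetylide, and Weinreb ketone synthesis stops at chelate 11, which releases the ynone only on the buffered quench, when diethylamine is already protonated.

**Step 6**
Reactants: 5 (1Z,3Z)-1-(benzyloxy)-1,3-bis(trimethylsilyloxy)penta-1,3-diene; 12 1-methoxyhex-1-yn-3-one
Product: 15 1-[6-(benzyloxy)-4-hydroxy-2-methoxy-3-methylphenyl]butan-1-one, via cyclohexadiene cycloadduct 13 (not isolated), via aryl trimethylsilyl ether 14 (not isolated)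
Conditions: 5 (1.5 equiv), toluene, 25 → 80 °C, sealed vessel, no Lewis acid; then THF/aqueous citric acid, 0 °C
Reagents that add atoms: none
Why: Proposed new method: the electron-rich diene 5, with its largest HOMO coefficient at the methyl-bearing terminus C4, should attack the push–pull ynone 12 at its methoxy-bearing β-carbon, and C1 of the diene then bonds to the α-carbon, either in one asynchronous transition state or through an allenolate/ketene-acetal cation pair, so the outer ring closes as a six-membered ring by [4+2] cycloaddition forming C(CH3)–C(OCH3) and C(OBn)–C(butanoyl). The closest known reaction type is the Diels–Alder/aromatisation of 1-alkoxy-1,3-bis(silyloxy)buta-1,3-dienes with alkynyl ketones and esters; new here is the methoxy donor on the alkyne carbon that must bond to a substituted diene terminus. In cycloadduct 13 the mixed ketal carbon and the C–H para to it are both doubly allylic, so thermal 1,4-elimination of trimethylsilanol (the better nucleofuge, leaving a benzyloxy-stabilised cation) should give arene 14, whose aryl silyl ether is hydrolysed on work-up. The two sp3 centres of 13 are lost on aromatisation, so no stereocontrol is needed. The selectivity required is regiochemical, CH3–C joined to CH3O–C, and it is secured by the matched polarisation of the partners, the β-carbon being the only electrophilic alkyne carbon of 12; Lewis acids are left out so that closure of C2 of the diene onto the ketone (a [3+3] salicylate pathway) does not compete.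

**Step 7**
Reactants: 15 1-[6-(benzyloxy)-4-hydroxy-2-methoxy-3-methylphenyl]butan-1-one
Product: 16 1-(4,6-dihydroxy-2-methoxy-3-methylphenyl)butan-1-one
Conditions: H2 (1 atm), 10% Pd/C, EtOAc, 25 °C
Reagents that add atoms: none
Why: Hydrogenolysis of an aryl benzyl ether; the hydrogen-bonded ortho-hydroxyaryl ketone should resist reduction under these mild conditions.

**Step 8**
Reactants: 16 1-(4,6-dihydroxy-2-methoxy-3-methylphenyl)butan-1-one
Product: 18 3-butanoyl-2,6-dihydroxy-4-methoxy-5-methylbenzaldehyde, via chloro(methoxy)methyl arene 17 (not isolated)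
Conditions: Cl2CHOMe (1.5 equiv), TiCl4 (3 equiv), CH2Cl2, −10 → 0 °C; then ice/1 M HCl
Reagents that add atoms: dichloromethyl methyl ether, COC(Cl)Cl; water, O
Why: Rieche formylation can only occur at the single unsubstituted ring carbon, which is activated by its two ortho hydroxyls.

**Step 9**
Reactants: 18 3-butanoyl-2,6-dihydroxy-4-methoxy-5-methylbenzaldehyde
Product: 19 1-[2,4-dihydroxy-3-(hydroxymethyl)-6-methoxy-5-methylphenyl]butan-1-one
Conditions: NaBH4 (1 equiv), THF/H2O (10:1), −10 → 0 °C; pH 6 phosphate buffer; used crude at once
Reagents that add atoms: none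
Why: Borohydride reduction is chemoselective for the aldehyde over the chelated aryl ketone, and low temperature with a buffered quench should stop it at the benzylic alcohol.

**Step 10**
Reactants: 20 (S)-2-methylbutanoic acid; 21 phloroglucinol
Product: 23 (2S)-2-methyl-1-(2,4,6-trihydroxyphenyl)butan-1-one, via (S)-2-methylbutanoyl chloride 22 (not isolated)
Conditions: (COCl)2, DMF (cat.), CH2Cl2, 0 → 25 °C, concentrate; then 21, AlCl3 (3.5 equiv), PhNO2/CH2Cl2, 0 → 25 °C; 1 M HCl
Reagents that add atoms: none
Why: Friedel–Crafts C-acylation of phloroglucinol stops at the monoketone because the acyl group deactivates the ring; the stereocentre comes from 20 and is protected by base-free acid chloride formation and a temperature at or below 25 °C, with enantiomeric purity to be checked on 23.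

**Step 11**
Reactants: 19 1-[2,4-dihydroxy-3-(hydroxymethyl)-6-methoxy-5-methylphenyl]butan-1-one (2.3 equiv); 23 (2S)-2-methyl-1-(2,4,6-trihydroxyphenyl)butan-1-one
Product: 26 agrimol B, (2S)-1-{3,5-bis[(3-butanoyl-2,6-dihydroxy-4-methoxy-5-methylphenyl)methyl]-2,4,6-trihydroxyphenyl}-2-methylbutan-1-one, via ortho-quinone methide 24 (not isolated), via monobenzylated phloroglucinol 25 (not isolated)
Conditions: 19 added slowly to 23, TsOH·H2O (10 mol %), MeCN, 0 → 25 °C
Reagents that add atoms: none
Why: Acid-catalysed ionisation of the ortho-hydroxybenzyl alcohol gives quinone methide 24, which undergoes Friedel–Crafts (Michael-type) C-alkylation at the two equivalent free positions of 23; 19 has no free ring carbon and cannot oligomerise, and the stereocentre of 23 is not touched under these mild conditions.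

**Compound list**

1 | methyl 3-oxopentanoate | CCC(=O)CC(=O)OC | starting material
2 | benzyl alcohol | OCc1ccccc1 | starting material
3 | benzyl 3-oxopentanoate | CCC(=O)CC(=O)OCc1ccccc1 | intermediate
4 | benzyl 3-(trimethylsilyloxy)pent-2-enoate (E/Z mixture) | CCC(O[Si](C)(C)C)=CC(=O)OCc1ccccc1 | intermediate
5 | (1Z,3Z)-1-(benzyloxy)-1,3-bis(trimethylsilyloxy)penta-1,3-diene | C/C=C(\O[Si](C)(C)C)/C=C(/OCc1ccccc1)O[Si](C)(C)C | intermediate
6 | butanoyl chloride | CCCC(=O)Cl | starting material
7 | N,O-dimethylhydroxylamine hydrochloride | CNOC.Cl | starting material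
8 | N-methoxy-N-methylbutanamide | CCCC(=O)N(C)OC | intermediate
9 | chloroacetaldehyde dimethyl acetal (2-chloro-1,1-dimethoxyethane) | COC(CCl)OC | starting material
10 | lithium methoxyacetylide | [Li]C#COC | intermediate (not isolated)
11 | lithium 1-methoxy-3-[methoxy(methyl)amino]hex-1-yn-3-olate | CCCC(O[Li])(C#COC)N(C)OC | intermediate (not isolated)
12 | 1-methoxyhex-1-yn-3-one | CCCC(=O)C#COC | intermediate
13 | 1-[6-(benzyloxy)-2-methoxy-3-methyl-4,6-bis(trimethylsilyloxy)cyclohexa-1,4-dien-1-yl]butan-1-one (diastereomer mixture) | CCCC(=O)C1=C(OC)C(C)C(O[Si](C)(C)C)=CC1(OCc2ccccc2)O[Si](C)(C)C | intermediate (not isolated)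
14 | 1-[6-(benzyloxy)-2-methoxy-3-methyl-4-(trimethylsilyloxy)phenyl]butan-1-one | CCCC(=O)c1c(OCc2ccccc2)cc(O[Si](C)(C)C)c(C)c1OC | intermediate (not isolated)
15 | 1-[6-(benzyloxy)-4-hydroxy-2-methoxy-3-methylphenyl]butan-1-one | CCCC(=O)c1c(OCc2ccccc2)cc(O)c(C)c1OC | intermediate
16 | 1-(4,6-dihydroxy-2-methoxy-3-methylphenyl)butan-1-one | CCCC(=O)c1c(O)cc(O)c(C)c1OC | intermediate
17 | 1-{3-[chloro(methoxy)methyl]-2,4-dihydroxy-6-methoxy-5-methylphenyl}butan-1-one | CCCC(=O)c1c(O)c(C(Cl)OC)c(O)c(C)c1OC | intermediate (not isolated)
18 | 3-butanoyl-2,6-dihydroxy-4-methoxy-5-methylbenzaldehyde | CCCC(=O)c1c(O)c(C=O)c(O)c(C)c1OC | intermediate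
19 | 1-[2,4-dihydroxy-3-(hydroxymethyl)-6-methoxy-5-methylphenyl]butan-1-one | CCCC(=O)c1c(O)c(CO)c(O)c(C)c1OC | intermediate
20 | (S)-2-methylbutanoic acid | O=C(O)[C@@H](C)CC | starting material
21 | phloroglucinol | Oc1cc(O)cc(O)c1 | starting material
22 | (2S)-2-methylbutanoyl chloride | O=C(Cl)[C@@H](C)CC | intermediate (not isolated)
23 | (2S)-2-methyl-1-(2,4,6-trihydroxyphenyl)butan-1-one | O=C(c1c(O)cc(O)cc1O)[C@@H](C)CC | intermediate
24 | 4-butanoyl-3-hydroxy-5-methoxy-6-methyl-2-methylidenecyclohexa-3,5-dien-1-one | CCCC(=O)C1=C(O)C(=C)C(=O)C(C)=C1OC | intermediate (not isolated)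
25 | (2S)-1-{3-[(3-butanoyl-2,6-dihydroxy-4-methoxy-5-methylphenyl)methyl]-2,4,6-trihydroxyphenyl}-2-methylbutan-1-one | CCCC(=O)c1c(O)c(Cc2c(O)cc(O)c(C(=O)[C@@H](C)CC)c2O)c(O)c(C)c1OC | intermediate (not isolated)
26 | agrimol B | CCCC(=O)c1c(O)c(Cc2c(O)c(Cc3c(O)c(C)c(OC)c(C(=O)CCC)c3O)c(O)c(C(=O)[C@@H](C)CC)c2O)c(O)c(C)c1OC | target

**Step count**

Total: 11 steps. Longest linear sequence: 8 steps (1, 2, 3, 6, 7, 8, 9, 11).

**Steps most likely to fail**

1. Step 6 (key cycloaddition). The methoxy donor lowers the electrophilicity of the alkyne and the first bond must form between two substituted carbons. The cycloaddition may therefore be outrun by silyl transfer or hydrolysis of the diene, may stop at the open-chain Michael stage, or may close through C2 of the diene onto the ketone. Fallback by known chemistry, setting out from 21 and 6 and returning at 16: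
   - Friedel–Crafts acylation of phloroglucinol with butanoyl chloride (AlCl3, PhNO2/CH2Cl2) should give 1-(2,4,6-trihydroxyphenyl)butan-1-one F1.
   - Nuclear C-methylation (MeI, NaOMe, MeOH) should give 1-(2,4,6-trihydroxy-3-methylphenyl)butan-1-one F2, to be separated from over-methylated material.
   - BnBr (2 equiv), K2CO3, acetone should etherify the free 4-hydroxyl and the less hindered chelated 6-hydroxyl to give 1-[4,6-bis(benzyloxy)-2-hydroxy-3-methylphenyl]butan-1-one F3, with the regioisomer removed by chromatography.
   - MeI, K2CO3, DMF should methylate the remaining hydroxyl between methyl and acyl to give 1-[4,6-bis(benzyloxy)-2-methoxy-3-methylphenyl]butan-1-one F4.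
   - Hydrogenolysis (H2, Pd/C, EtOAc) then gives 16.

2. Step 11 (twofold benzylation, fed by step 9). Alcohol 19 may ionise before it meets 23 and condense with itself with extrusion of formaldehyde. The second benzylation may lag behind the first, acid may shuffle aryl groups across the methylene bridges, and step 9 may over-reduce the aldehyde to a methyl group. Fallback with reversed polarity, setting out from 23 and 16 and returning at 26:
   - Twofold Mannich aminomethylation of 23 with dimethyl(methylidene)ammonium iodide (2.2 equiv, MeCN, 25 °C; NaHCO3) should give (2S)-1-{3,5-bis[(dimethylamino)methyl]-2,4,6-trihydroxyphenyl}-2-methylbutan-1-one F5.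
   - Heating F5 with 16 (2.2 equiv) in dioxane at 90–100 °C under a nitrogen stream should expel dimethylamine, and the quinone methides formed on the central ring are trapped at the single free carbon of 16 to give 26. This route bypasses steps 8 and 9.

3. Step 5 (ynone). Diethylamine set free on quench may add in conjugate fashion to the ynone, the ynol ether may hydrate under acid, and residual amide base may attack 8. Fallback setting out from 9 (through 10, generated as in step 5) and returning at 12:
   - Addition of 10 to butanal (THF, −78 °C) with a neutral aqueous work-up that removes the amine should give racemic 1-methoxyhex-1-yn-3-ol F6.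
   - Oxidation of the propargylic alcohol with MnO2 in CH2Cl2 at 25 °C under neutral conditions then gives 12.

**Further compounds**

F1 | step 6 | 1-(2,4,6-trihydroxyphenyl)butan-1-one | CCCC(=O)c1c(O)cc(O)cc1O
F2 | step 6 | 1-(2,4,6-trihydroxy-3-methylphenyl)butan-1-one | CCCC(=O)c1c(O)cc(O)c(C)c1O
F3 | step 6 | 1-[4,6-bis(benzyloxy)-2-hydroxy-3-methylphenyl]butan-1-one | CCCC(=O)c1c(OCc2ccccc2)cc(OCc2ccccc2)c(C)c1O
F4 | step 6 | 1-[4,6-bis(benzyloxy)-2-methoxy-3-methylphenyl]butan-1-one | CCCC(=O)c1c(OCc2ccccc2)cc(OCc2ccccc2)c(C)c1OC
F5 | step 11 | (2S)-1-{3,5-bis[(dimethylamino)methyl]-2,4,6-trihydroxyphenyl}-2-methylbutan-1-one | O=C(c1c(O)c(CN(C)C)c(O)c(CN(C)C)c1O)[C@@H](C)CC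
F6 | step 5 | 1-methoxyhex-1-yn-3-ol (racemic) | CCCC(O)C#COC
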